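**Plan**
1. Retrosynthesis first removes two tropolone O-methyl helpers, then cuts both dihydropyran rings at once, at O1–C2 and C3–C4 in the left ring and at O1′–C2′ and C3′–C4′ in the right ring: a double retro-hetero-Diels–Alder to two molecules of one tropolone ortho-quinone methide and (3E,5E,7E)-nona-1,3,5,7-tetraene.
2. Enabling feature: each O-ring is fused to the same seven-membered ring through the unit O1–C9a=C4a–C4H2, so each is the [4+2] adduct of the oxadiene O=C–C=CH2 of one quinone methide with a terminal C=C of a linear C9 polyene (vinyl end gives the right ring, E-propenyl end the left ring); both O-bearing carbons are R.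
3. Forward: the tetraene by one olefination; the seven-membered ring by oxidopyrylium [5+2] cycloaddition, reductive scission of the oxygen bridge and oxidation to the hydroxytropone; ester reduction gives the quinone methide precursor; a three-component double cycloaddition closes both pyran rings; hydrolysis of the two methoxytropones ends the route.
4. Stereochemistry: C2/C3 trans from the E-propenyl geometry (suprafacial addition); C2 and C2′ from one chiral Brønsted acid acting with the same facial sense at both chain ends; no stereocentre is touched afterwards.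

Key step: step 7

Remark: the sense of induction of the chiral acid in step 7 cannot be predicted with certainty; the (R)-catalyst is assumed to give the (2R,3R,2′R) product, and its mirror image would be used otherwise.
Remark: hydroxytropones 12 and 13 are rapidly exchanging tautomers and are drawn as the 4-hydroxy-2-methoxytropone forms.

Step 1
Reactants: 1 diethyl allylphosphonate; 2 (2E,4E)-hexa-2,4-dienal
Product: 4 (3E,5E,7E)-nona-1,3,5,7-tetraene, via lithiated diethyl allylphosphonate 3 (not isolated)
Conditions: n-BuLi, THF, −78 °C; then 2, HMPA, −78 °C → rt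
Reagents that add atoms: none
Why: Horner–Wadsworth–Emmons olefination with a lithiated allylic phosphonate, which in the presence of HMPA attacks the aldehyde through its α-carbon and eliminates to the new E double bond (a known route to terminal E-1,3-dienes), while the two E double bonds of 2 are not touched; 4 should be kept cold, under argon and in solution.

Step 2
Reactants: 5 3-hydroxy-4H-pyran-4-one
Product: 6 3-hydroxy-4-methoxypyrylium trifluoromethanesulfonate
Conditions: MeOTf, CH2Cl2, reflux
Reagents that add atoms: methyl trifluoromethanesulfonate, COS(=O)(=O)C(F)(F)F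
Why: O-alkylation of the pyranone carbonyl oxygen (the most nucleophilic site, giving an aromatic pyrylium ion) is the established activation of 3-hydroxy-4-pyranones for oxidopyrylium chemistry, and the methyl group introduced here later serves as the tropolone protecting group.

Step 3
Reactants: 6 3-hydroxy-4-methoxypyrylium trifluoromethanesulfonate; 7 methyl but-2-ynoate
Product: 9 methyl 3-methoxy-7-methyl-2-oxo-8-oxabicyclo[3.2.1]octa-3,6-diene-6-carboxylate (racemic), via 4-methoxypyrylium-3-olate 8 (not isolated)
Conditions: PhNMe2, 7 (excess), CHCl3, 100 °C (sealed tube)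
Reagents that add atoms: none
Why: Deprotonation gives the oxidopyrylium ylide, which undergoes [5+2] cycloaddition across C-2/C-6 with the ynoate; the nucleophilic ylide terminus next to the oxido carbon bonds to the β-carbon of the ynoate, so the ester should end at C-6 and the methyl at C-7 (the usual regiochemistry with acceptor-substituted 2π partners), and the two bridgehead stereocentres are erased in steps 4 and 5.

Step 4
Reactants: 9 methyl 3-methoxy-7-methyl-2-oxo-8-oxabicyclo[3.2.1]octa-3,6-diene-6-carboxylate
Product: 10 methyl 7-hydroxy-5-methoxy-2-methyl-4-oxocyclohepta-1,5-diene-1-carboxylate (racemic)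
Conditions: SmI2, THF/MeOH, −78 °C; pH 7 buffer at −78 °C
Reagents that add atoms: none
Why: SmI2 reduction of an α-alkoxy ketone, in which two single-electron transfers to the ketone trigger β-scission of the C-1–O bridge bond (aligned with the carbonyl π system and also γ to the enoate) and MeOH protonates the resulting enolate; the cold neutral quench is meant to keep the hydroxy dienone from dehydrating.

Step 5
Reactants: 10 methyl 7-hydroxy-5-methoxy-2-methyl-4-oxocyclohepta-1,5-diene-1-carboxylate
Product: 12 methyl 2-hydroxy-4-methoxy-7-methyl-5-oxocyclohepta-1,3,6-triene-1-carboxylate, via diketone tautomer 11 (not isolated)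
Conditions: Dess–Martin periodinane, NaHCO3, CH2Cl2, 0 °C → rt
Reagents that add atoms: none
Why: Dess–Martin oxidation of the allylic secondary alcohol gives a cycloheptadiene-dione that should enolize spontaneously to the aromatic hydroxytropone (driven by tropone aromaticity and the hydrogen bond to the ester), under buffered conditions that avoid loss of water from 10.

Step 6
Reactants: 12 methyl 2-hydroxy-4-methoxy-7-methyl-5-oxocyclohepta-1,3,6-triene-1-carboxylate
Product: 13 4-hydroxy-5-(hydroxymethyl)-2-methoxy-6-methylcyclohepta-2,4,6-trien-1-one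
Conditions: i-Bu2AlH (4 equiv), CH2Cl2, −78 → −40 °C; aq. KNaC4H4O6
Reagents that add atoms: none
Why: Hydride reduction of a salicylate-type ester, in which the first equivalent of i-Bu2AlH deprotonates the acidic 4-OH, the aluminium enolate chelates and activates the neighbouring ester and at the same time makes the ring a delocalized oxidotropone that resists hydride addition, so that the ester should be reduced to the primary alcohol at low temperature.

Step 7
Reactants: 13 4-hydroxy-5-(hydroxymethyl)-2-methoxy-6-methylcyclohepta-2,4,6-trien-1-one (two molecules); 4 (3E,5E,7E)-nona-1,3,5,7-tetraene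
Product: 16 (2R,3R)-8-methoxy-2-{(1E,3E)-4-[(2R)-8-methoxy-5-methyl-7-oxo-2,3,4,7-tetrahydrocyclohepta[b]pyran-2-yl]buta-1,3-dien-1-yl}-3,5-dimethyl-3,4-dihydrocyclohepta[b]pyran-7(2H)-one, via ortho-quinone methide 14 (not isolated), via mono-cycloadduct 15 (not isolated)
Conditions: (R)-3,3′-bis(2,4,6-triisopropylphenyl)-BINOL N-triflylphosphoramide (10 mol %), 5 Å MS, PhCF3, 0 °C → rt, slow addition of 13 (2.3 equiv) to 4
Reagents that add atoms: none
Why: Proposed new method: the chiral Brønsted acid should dehydrate 13 to the tropolone ortho-quinone methide 14, hold it as a hydrogen-bonded contact ion pair at the C-4 carbonyl oxygen, and let its oxadiene (O=C4–C5=CH2) add in an inverse-electron-demand hetero-Diels–Alder reaction to the vinyl end and then to the E-propenyl end of 4; the closest known reaction type is the chiral N-triflylphosphoramide-catalysed [4+2] cycloaddition of in situ generated ortho-quinone methides with unactivated alkenes, which has not been shown for tropolone-derived quinone methides or for polyene termini. Each dihydropyran ring closes by a concerted, asynchronous [4π+2π] cycloaddition in which the CH2–C bond to the terminal polyene carbon leads and the O–C bond to the neighbouring carbon follows (in the stepwise limit a six-membered O-closure on the near end of a polyenyl cation), and O–C closure restores the aromatic tropone. The trans relation of the C-3 methyl and the C-2 dienyl group follows from suprafacial addition to the E-propenyl double bond; the absolute configuration at C-2 and C-2′ is set by the catalyst, which meets the same kind of alkene face at both chain ends (both centres are R), and C-3 follows from C-2 through the alkene geometry. The step needs site selectivity for the two terminal double bonds (attack of the methide carbon at a chain end gives the most delocalized polyenyl cation character, and after the first addition the terminus next to the new C–O centre is inductively and sterically deactivated), O-to-internal-carbon regioselectivity (same polarization) and hetero- over carbo-Diels–Alder periselectivity (rearomatization on O–C closure). Because two independent catalyst-controlled events are combined, most of the minor enantiomer should be diverted into the heterochiral diastereomer, which chromatography removes.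

Step 8
Reactants: 16 (2R,3R)-8-methoxy-2-{(1E,3E)-4-[(2R)-8-methoxy-5-methyl-7-oxo-2,3,4,7-tetrahydrocyclohepta[b]pyran-2-yl]buta-1,3-dien-1-yl}-3,5-dimethyl-3,4-dihydrocyclohepta[b]pyran-7(2H)-one
Product: 17 (2R,3R)-8-hydroxy-2-{(1E,3E)-4-[(2R)-8-hydroxy-5-methyl-7-oxo-2,3,4,7-tetrahydrocyclohepta[b]pyran-2-yl]buta-1,3-dien-1-yl}-3,5-dimethyl-3,4-dihydrocyclohepta[b]pyran-7(2H)-one (CNP0332980.1)
Conditions: LiOH, THF/H2O, 50 °C; then AcOH (pH 5)
Reagents that add atoms: lithium hydroxide, [Li+].[OH-]
Why: Addition–elimination of hydroxide at the methoxy-bearing C-8 of each 2-methoxytropone (vinylogous ester saponification at the most electrophilic ring position) should give tropolonates that are inert to further attack, while the allylic ether stereocentres and the E,E-diene are stable to base and the mild acidification avoids ionization of the allylic C–O bonds.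

**Compound list**
1 | diethyl allylphosphonate | C=CCP(=O)(OCC)OCC | starting material
2 | (2E,4E)-hexa-2,4-dienal | C/C=C/C=C/C=O | starting material
3 | lithiated diethyl allylphosphonate | [Li+].C=C[CH-]P(=O)(OCC)OCC | intermediate
4 | (3E,5E,7E)-nona-1,3,5,7-tetraene | C=C/C=C/C=C/C=C/C | intermediate
5 | 3-hydroxy-4H-pyran-4-one | O=c1ccocc1O | starting material
6 | 3-hydroxy-4-methoxypyrylium trifluoromethanesulfonate | COc1cc[o+]cc1O.[O-]S(=O)(=O)C(F)(F)F | intermediate
7 | methyl but-2-ynoate | CC#CC(=O)OC | starting material
8 | 4-methoxypyrylium-3-olate (oxidopyrylium ylide) | COc1cc[o+]cc1[O-] | intermediate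
9 | methyl 3-methoxy-7-methyl-2-oxo-8-oxabicyclo[3.2.1]octa-3,6-diene-6-carboxylate (racemic, one enantiomer drawn) | O=C1C(OC)=C[C@H]2O[C@@H]1C(C)=C2C(=O)OC | intermediate
10 | methyl 7-hydroxy-5-methoxy-2-methyl-4-oxocyclohepta-1,5-diene-1-carboxylate (racemic) | O=C1CC(C)=C(C(=O)OC)C(O)C=C1OC | intermediate
11 | methyl 5-methoxy-2-methyl-4,7-dioxocyclohepta-1,5-diene-1-carboxylate | O=C1CC(C)=C(C(=O)OC)C(=O)C=C1OC | intermediate
12 | methyl 2-hydroxy-4-methoxy-7-methyl-5-oxocyclohepta-1,3,6-triene-1-carboxylate | COC(=O)c1c(O)cc(OC)c(=O)cc1C | intermediate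
13 | 4-hydroxy-5-(hydroxymethyl)-2-methoxy-6-methylcyclohepta-2,4,6-trien-1-one | COc1cc(O)c(CO)c(C)cc1=O | intermediate
14 | 2-methoxy-6-methyl-5-methylidenecyclohepta-2,6-diene-1,4-dione (tropolone ortho-quinone methide) | C=C1C(=O)C=C(OC)C(=O)C=C1C | intermediate
15 | (2R)-2-[(1E,3E,5E)-hepta-1,3,5-trien-1-yl]-8-methoxy-5-methyl-3,4-dihydrocyclohepta[b]pyran-7(2H)-one | C/C=C/C=C/C=C/[C@H]1CCc2c(C)cc(=O)c(OC)cc2O1 | intermediate
16 | (2R,3R)-8-methoxy-2-{(1E,3E)-4-[(2R)-8-methoxy-5-methyl-7-oxo-2,3,4,7-tetrahydrocyclohepta[b]pyran-2-yl]buta-1,3-dien-1-yl}-3,5-dimethyl-3,4-dihydrocyclohepta[b]pyran-7(2H)-one | Cc1cc(=O)c(OC)cc2c1C[C@@H](C)[C@H](/C=C/C=C/[C@H]1CCc3c(C)cc(=O)c(OC)cc3O1)O2 | intermediate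
17 | (2R,3R)-8-hydroxy-2-{(1E,3E)-4-[(2R)-8-hydroxy-5-methyl-7-oxo-2,3,4,7-tetrahydrocyclohepta[b]pyran-2-yl]buta-1,3-dien-1-yl}-3,5-dimethyl-3,4-dihydrocyclohepta[b]pyran-7(2H)-one | Cc1cc(=O)c(O)cc2c1C[C@@H](C)[C@H](/C=C/C=C/[C@H]1CCc3c(C)cc(=O)c(O)cc3O1)O2 | target

Total step count: 8. Longest linear sequence: 7 steps (5 → 6 → 9 → 10 → 12 → 13 → 16 → 17).

**Steps most likely to fail**

Step 7 (Proposed new method). What may go wrong:
- poor facial discrimination at one or both chain ends;
- acid-induced reversible ionization of the allylic C–O bonds, with loss of configuration;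
- cationic oligomerization of the tetraene;
- self-alkylation of 13 at its nucleophilic C-3 by the quinone methide.

The fallback uses known chemistry, sets out from 13 and 4 and comes back at 16. The components are heated without catalyst in toluene at 140–150 °C in a sealed tube with BHT. Thermal dehydration of a hydroxymethyl hydroxytropone to its quinone methide and trapping by an alkene is a known reaction type. The trans ring relation is still fixed by the alkene geometry, but absolute control is lost, so 16 should form together with:
- the enantiomer of 16 F1;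
- the (2S,3S,2′R) diastereomer F2;
- the (2R,3R,2′S) diastereomer F3.

Chromatography on silica would separate the diastereomeric pairs, and preparative HPLC on a chiral stationary phase would separate 16 from F1.

Step 4. What may go wrong:
- electron transfer into the enone may break the other bridge C–O bond through the vinylogous path;
- the ring-opened hydroxy dienone may aromatize by loss of water before it is oxidized, which would remove the oxygen needed at C-4.

The fallback sets out from 9 and comes back at 12.
- Luche reduction (NaBH4, CeCl3·7H2O, MeOH, −78 °C) converts the ketone into the allylic alcohol methyl 2-hydroxy-3-methoxy-7-methyl-8-oxabicyclo[3.2.1]octa-3,6-diene-6-carboxylate F4. Without the ketone there is no enone pathway and no aromatization by dehydration.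
- SmI2 in THF/MeOH (with H2O/Et3N if needed) then reduces only the enoate and expels the γ-oxygen at C-1, giving the diol ester methyl 4,7-dihydroxy-5-methoxy-2-methylcyclohepta-2,5-diene-1-carboxylate F5.
- Excess Dess–Martin periodinane oxidizes both secondary alcohols to the diketo ester methyl 5-methoxy-2-methyl-4,7-dioxocyclohepta-2,5-diene-1-carboxylate F6, which enolizes to 12.

F4 and F5 would be stereoisomer mixtures; their stereocentres are erased in 12.

Step 6. What may go wrong:
- hydride addition to the tropone ring;
- over-reduction of the benzylic-type aluminium alkoxide to a methyl group through elimination to the quinone methide.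

The fallback reduces before the ring is aromatic, sets out from 9 and comes back at 13.
- i-Bu2AlH (CH2Cl2, −78 °C) reduces ketone and ester of 9 to the diol 6-(hydroxymethyl)-3-methoxy-7-methyl-8-oxabicyclo[3.2.1]octa-3,6-dien-2-ol F7.
- TBSCl/imidazole silylates the primary hydroxyl, giving the silyl ether 6-[(tert-butyldimethylsilyloxy)methyl]-3-methoxy-7-methyl-8-oxabicyclo[3.2.1]octa-3,6-dien-2-ol F8.
- Dess–Martin periodinane restores the ketone 6-[(tert-butyldimethylsilyloxy)methyl]-3-methoxy-7-methyl-8-oxabicyclo[3.2.1]octa-3,6-dien-2-one F9.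
- SmI2 in THF/MeOH opens the bridge as in step 4, giving the hydroxy ketone 3-[(tert-butyldimethylsilyloxy)methyl]-4-hydroxy-6-methoxy-2-methylcyclohepta-2,5-dien-1-one... named from the ring as 5-[(tert-butyldimethylsilyloxy)methyl]-4-hydroxy-2-methoxy-6-methylcyclohepta-2,5-dien-1-one F10.
- Dess–Martin periodinane gives the diketone 5-[(tert-butyldimethylsilyloxy)methyl]-2-methoxy-6-methylcyclohepta-2,5-diene-1,4-dione F11.
- F11 enolizes to the tropone silyl ether 5-[(tert-butyldimethylsilyloxy)methyl]-4-hydroxy-2-methoxy-6-methylcyclohepta-2,4,6-trien-1-one F12.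
- HF·pyridine in THF removes the silyl group to give 13.

**Further compounds**
F1 | step 7 | (2S,3S)-8-methoxy-2-{(1E,3E)-4-[(2S)-8-methoxy-5-methyl-7-oxo-2,3,4,7-tetrahydrocyclohepta[b]pyran-2-yl]buta-1,3-dien-1-yl}-3,5-dimethyl-3,4-dihydrocyclohepta[b]pyran-7(2H)-one (enantiomer of 16) | Cc1cc(=O)c(OC)cc2c1C[C@H](C)[C@@H](/C=C/C=C/[C@@H]1CCc3c(C)cc(=O)c(OC)cc3O1)O2
F2 | step 7 | (2S,3S,2′R) diastereomer of 16 | Cc1cc(=O)c(OC)cc2c1C[C@H](C)[C@@H](/C=C/C=C/[C@H]1CCc3c(C)cc(=O)c(OC)cc3O1)O2
F3 | step 7 | (2R,3R,2′S) diastereomer of 16 | Cc1cc(=O)c(OC)cc2c1C[C@@H](C)[C@H](/C=C/C=C/[C@@H]1CCc3c(C)cc(=O)c(OC)cc3O1)O2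
F4 | step 4 | methyl 2-hydroxy-3-methoxy-7-methyl-8-oxabicyclo[3.2.1]octa-3,6-diene-6-carboxylate (racemic, C-2 epimers) | OC1C(OC)=C[C@H]2O[C@@H]1C(C)=C2C(=O)OC
F5 | step 4 | methyl 4,7-dihydroxy-5-methoxy-2-methylcyclohepta-2,5-diene-1-carboxylate (stereoisomer mixture) | COC(=O)C1C(O)C=C(OC)C(O)C=C1C
F6 | step 4 | methyl 5-methoxy-2-methyl-4,7-dioxocyclohepta-2,5-diene-1-carboxylate | COC(=O)C1C(=O)C=C(OC)C(=O)C=C1C
F7 | step 6 | 6-(hydroxymethyl)-3-methoxy-7-methyl-8-oxabicyclo[3.2.1]octa-3,6-dien-2-ol (racemic, C-2 epimers) | OC1C(OC)=C[C@H]2O[C@@H]1C(C)=C2CO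
F8 | step 6 | 6-[(tert-butyldimethylsilyloxy)methyl]-3-methoxy-7-methyl-8-oxabicyclo[3.2.1]octa-3,6-dien-2-ol | OC1C(OC)=C[C@H]2O[C@@H]1C(C)=C2CO[Si](C)(C)C(C)(C)C
F9 | step 6 | 6-[(tert-butyldimethylsilyloxy)methyl]-3-methoxy-7-methyl-8-oxabicyclo[3.2.1]octa-3,6-dien-2-one | O=C1C(OC)=C[C@H]2O[C@@H]1C(C)=C2CO[Si](C)(C)C(C)(C)C
F10 | step 6 | 5-[(tert-butyldimethylsilyloxy)methyl]-4-hydroxy-2-methoxy-6-methylcyclohepta-2,5-dien-1-one (racemic) | O=C1CC(C)=C(CO[Si](C)(C)C(C)(C)C)C(O)C=C1OC
F11 | step 6 | 5-[(tert-butyldimethylsilyloxy)methyl]-2-methoxy-6-methylcyclohepta-2,5-diene-1,4-dione | O=C1CC(C)=C(CO[Si](C)(C)C(C)(C)C)C(=O)C=C1OC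
F12 | step 6 | 5-[(tert-butyldimethylsilyloxy)methyl]-4-hydroxy-2-methoxy-6-methylcyclohepta-2,4,6-trien-1-one | COc1cc(O)c(CO[Si](C)(C)C(C)(C)C)c(C)cc1=O
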